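**Strategy.** The route rests on disconnecting the 2-(acyloxymethyl)acrylic acid unit embedded in the seven-membered lactone (2-benzoxepin-1-one ring: O2–C3H2–C4(CO2H)=C5H). A tandem oxa-Michael addition/intramolecular Horner–Wadsworth–Emmons reaction of a carboxylate with tert-butyl 2-(diethoxyphosphoryl)acrylate forms the O2–C3 bond and the C4=C5 double bond in one operation. Its precursor is a five-membered γ-hydroxy-γ-lactone (pseudo-acid) that masks the trans formyl and carboxyl groups on the cyclohexane and is thereby ring-expanded by three carbons. Both terpenoid halves come from (R)-cryptone and are joined by carboxylate opening of a spiro-epoxide.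

Key step: step 15

Remark: in the Why lines the six-membered rings carry p-menthane locants (C1 bears the CH2O carbon C7, C4 the isopropyl group); the lactol carbon of 31 is a mixture of epimers, which is irrelevant because it becomes the alkene CH.

Step 1
Reactants: 1 3-methylbutanal; 2 but-3-en-2-one
Product: 4 (4R)-4-isopropylcyclohex-2-en-1-one, via keto aldehyde 3 (not isolated)
Conditions: (R)-2-[methoxy(diphenyl)methyl]pyrrolidine (5 mol %), ethyl 3,4-dihydroxybenzoate (20 mol %), neat, 4 °C; then aq KOH, Bu4NOH (cat.), THF/Et2O, reflux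
Reagents that add atoms: none
Why: Enamine-catalysed Michael addition of the aldehyde to the enone sets the isopropyl-bearing centre by attack on the enamine face remote from the diarylmethyl group, and the intramolecular aldol condensation that follows closes the cyclohexenone without touching that centre.

Step 2
Reactants: 4 (4R)-4-isopropylcyclohex-2-en-1-one; 5 vinylmagnesium bromide
Product: 7 (3R,4R)-4-isopropyl-3-vinylcyclohex-1-en-1-yl trifluoromethanesulfonate, via magnesium enolate 6 (not isolated)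
Conditions: 5, CuBr·SMe2 (10 mol %), THF, –78 °C; then PhNTf2, DMPU, –78 °C → rt
Reagents that add atoms: N-phenylbis(trifluoromethanesulfonimide) FC(F)(F)S(=O)(=O)N(c1ccccc1)S(=O)(=O)C(F)(F)F
Why: Copper-catalysed conjugate addition of the Grignard reagent should occur anti to the adjacent isopropyl group (3,4-trans), and the regiodefined enolate is trapped on oxygen as the C1=C2 enol triflate.

Step 3
Reactants: 7 (3R,4R)-4-isopropyl-3-vinylcyclohex-1-en-1-yl trifluoromethanesulfonate
Product: 9 (3R,4R)-3-(dimethoxymethyl)-4-isopropylcyclohex-1-en-1-yl trifluoromethanesulfonate, via aldehyde 8 (not isolated)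
Conditions: O3, CH2Cl2/MeOH, –78 °C; Me2S, –78 °C → rt; then HC(OMe)3, TsOH·H2O (cat.), rt
Reagents that add atoms: trimethyl orthoformate COC(OC)OC
Why: Ozonolysis should cleave the electron-rich vinyl group much faster than the triflate-deactivated enol double bond, and the aldehyde is acetalised in the same pot under acid, so its alpha centre never meets base.

Step 4
Reactants: 9 (3R,4R)-3-(dimethoxymethyl)-4-isopropylcyclohex-1-en-1-yl trifluoromethanesulfonate; 10 (tributylstannyl)methanol
Product: 11 [(3R,4R)-3-(dimethoxymethyl)-4-isopropylcyclohex-1-en-1-yl]methanol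
Conditions: Pd(PPh3)4 (5 mol %), LiCl (3 equiv), 1,4-dioxane, 100 °C
Reagents that add atoms: none
Why: Stille coupling of the alkenyl triflate with the hydroxymethylstannane replaces OTf by CH2OH (C7) without moving the double bond.

Step 5
Reactants: 11 [(3R,4R)-3-(dimethoxymethyl)-4-isopropylcyclohex-1-en-1-yl]methanol
Product: 13 (3R,4R)-1-(chloromethyl)-3-(dimethoxymethyl)-4-isopropylcyclohex-1-ene, via allylic mesylate 12 (not isolated)
Conditions: MsCl, 2,4,6-collidine, LiCl, DMF, 0 °C
Reagents that add atoms: lithium chloride [Li+].[Cl-]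
Why: Mesylation followed by in situ SN2 displacement with chloride gives the primary allylic chloride under buffered conditions that spare the acetal.

Step 6
Reactants: 13 (3R,4R)-1-(chloromethyl)-3-(dimethoxymethyl)-4-isopropylcyclohex-1-ene; 14 di-tert-butyl dicarbonate
Product: 16 tert-butyl (1S,2R,3R)-2-(dimethoxymethyl)-3-isopropyl-6-methylidenecyclohexane-1-carboxylate, via allylmagnesium chloride 15 (not isolated)
Conditions: Mg turnings (activated, excess), THF, 0 °C, slow addition; then 14, –78 → 0 °C; aq NH4Cl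
Reagents that add atoms: none
Why: Acylation of the allylic Grignard reagent through a six-membered SE2′ transition state should place the ester on ring carbon C2 and move the double bond to the exocyclic C1=C7 position, with the electrophile approaching anti to the neighbouring dimethoxymethyl group (2,3-trans); the hindered tert-butyl ester resists a second addition.

Step 7
Reactants: 16 tert-butyl (1S,2R,3R)-2-(dimethoxymethyl)-3-isopropyl-6-methylidenecyclohexane-1-carboxylate
Product: 17 tert-butyl (1S,2R,3R,6S)-2-(dimethoxymethyl)-6-hydroxy-6-(hydroxymethyl)-3-isopropylcyclohexane-1-carboxylate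
Conditions: OsO4 (2 mol %), N-methylmorpholine N-oxide (1.5 equiv), acetone/H2O, rt
Reagents that add atoms: N-methylmorpholine N-oxide C[N+]1([O-])CCOCC1; water O
Why: Catalytic OsO4 dihydroxylation of the exocyclic alkene should occur from the equatorial direction, the face away from the equatorial ester on C2 and free of 1,3-diaxial hydrogens, giving the equatorial tertiary OH and the axial CH2OH cis to the ester.

Step 8
Reactants: 17 tert-butyl (1S,2R,3R,6S)-2-(dimethoxymethyl)-6-hydroxy-6-(hydroxymethyl)-3-isopropylcyclohexane-1-carboxylate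
Product: 18 tert-butyl (1S,2R,3R,6S)-2-(dimethoxymethyl)-6-hydroxy-3-isopropyl-6-{[(4-methylbenzenesulfonyl)oxy]methyl}cyclohexane-1-carboxylate
Conditions: TsCl, pyridine, CH2Cl2, 0 °C → rt
Reagents that add atoms: 4-methylbenzenesulfonyl chloride Cc1ccc(cc1)S(Cl)(=O)=O
Why: Sulfonylation is selective for the primary hydroxyl of the primary/tertiary 1,2-diol, and the bulky tert-butyl ester is too unreactive to lactonise with the neighbouring CH2OH.

Step 9
Reactants: 11 [(3R,4R)-3-(dimethoxymethyl)-4-isopropylcyclohex-1-en-1-yl]methanol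
Product: 19 (1R,6R)-3-(hydroxymethyl)-6-isopropylcyclohex-2-ene-1-carbaldehyde
Conditions: pyridinium 4-toluenesulfonate (cat.), acetone/H2O (10:1), 40 °C
Reagents that add atoms: water O
Why: Mild acid-catalysed acetal hydrolysis frees the aldehyde without base, so the beta,gamma-unsaturated aldehyde should neither epimerise nor move its double bond into conjugation.

Step 10
Reactants: 19 (1R,6R)-3-(hydroxymethyl)-6-isopropylcyclohex-2-ene-1-carbaldehyde; 20 (4-methoxyphenyl)methanol; 21 ethyl 2-(diethoxyphosphoryl)prop-2-enoate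
Product: 23 ethyl (2E)-3-[(1R,6R)-3-(hydroxymethyl)-6-isopropylcyclohex-2-en-1-yl]-2-{[(4-methoxyphenyl)methoxy]methyl}prop-2-enoate, via phosphonate carbanion 22 (not isolated)
Conditions: 20 (3 equiv), NaH (1.1 equiv), THF, 0 °C; 21 (1.2 equiv), 0 °C; then 19, –78 → 0 °C
Reagents that add atoms: none
Why: Tandem oxa-Michael addition of the alkoxide to the 2-phosphonoacrylate and Horner–Wadsworth–Emmons olefination of the aldehyde builds the 2-(alkoxymethyl)acrylate in one pot; an alpha-substituted diethyl phosphonoacetate with an alpha-branched aldehyde should favour the E isomer (ring trans to the ester), and excess neutral alcohol 20 suppresses exchange with the substrate hydroxyl.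

Step 11
Reactants: 23 ethyl (2E)-3-[(1R,6R)-3-(hydroxymethyl)-6-isopropylcyclohex-2-en-1-yl]-2-{[(4-methoxyphenyl)methoxy]methyl}prop-2-enoate
Product: 24 (2E)-3-[(1R,6R)-3-(hydroxymethyl)-6-isopropylcyclohex-2-en-1-yl]-2-{[(4-methoxyphenyl)methoxy]methyl}prop-2-enoic acid
Conditions: LiOH·H2O, THF/MeOH/H2O, rt; then 1 M HCl to pH 3
Reagents that add atoms: lithium hydroxide [Li+].[OH-]
Why: Saponification of the ethyl ester leaves the ether, the allylic alcohol and the alkene geometry untouched.

Step 12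
Reactants: 25 tert-butyl 2-(diethoxyphosphoryl)acetate; 26 paraformaldehyde
Product: 28 tert-butyl 2-(diethoxyphosphoryl)prop-2-enoate, via methanol adduct 27 (not isolated)
Conditions: piperidine (cat.), MeOH, reflux; then H3PO4 (cat.), toluene, reflux with removal of MeOH
Reagents that add atoms: none
Why: Knoevenagel condensation of the phosphonoacetate with formaldehyde gives the methanol adduct, which loses methanol under mild acid to the 2-phosphonoacrylate; the weak acid is chosen to spare the tert-butyl ester.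

Step 13
Reactants: 18 tert-butyl (1S,2R,3R,6S)-2-(dimethoxymethyl)-6-hydroxy-3-isopropyl-6-{[(4-methylbenzenesulfonyl)oxy]methyl}cyclohexane-1-carboxylate; 24 (2E)-3-[(1R,6R)-3-(hydroxymethyl)-6-isopropylcyclohex-2-en-1-yl]-2-{[(4-methoxyphenyl)methoxy]methyl}prop-2-enoic acid
Product: 30 tert-butyl (1S,2R,3R,6S)-2-(dimethoxymethyl)-6-hydroxy-6-{[((2E)-3-[(1R,6R)-3-(hydroxymethyl)-6-isopropylcyclohex-2-en-1-yl]-2-{[(4-methoxyphenyl)methoxy]methyl}prop-2-enoyl)oxy]methyl}-3-isopropylcyclohexane-1-carboxylate, via spiro-epoxide 29 (not isolated)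
Conditions: Cs2CO3 (1.0 equiv), 24 (1.5 equiv), DMF, 60 °C
Reagents that add atoms: none
Why: Intramolecular Williamson closure of the hydroxy tosylate gives the spiro-epoxide with retention at C1, and SN2 opening at its CH2 terminus by the cesium carboxylate forms the ester and the tertiary alcohol directly, so no free CH2OH is ever exposed next to the C2 ester; excess acid 24 buffers the tertiary alkoxide.

Step 14
Reactants: 30 tert-butyl (1S,2R,3R,6S)-2-(dimethoxymethyl)-6-hydroxy-6-{[((2E)-3-[(1R,6R)-3-(hydroxymethyl)-6-isopropylcyclohex-2-en-1-yl]-2-{[(4-methoxyphenyl)methoxy]methyl}prop-2-enoyl)oxy]methyl}-3-isopropylcyclohexane-1-carboxylate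
Product: 31 [(3aR,4R,7S,7aS)-3,7-dihydroxy-4-isopropyl-1-oxooctahydro-2-benzofuran-7-yl]methyl (2E)-2-(hydroxymethyl)-3-[(1R,6R)-3-(hydroxymethyl)-6-isopropylcyclohex-2-en-1-yl]prop-2-enoate
Conditions: TFA/CH2Cl2/H2O (5:4:1), anisole, 0 °C → rt; then brief aq NaHCO3/MeOH and acidification to pH 3
Reagents that add atoms: water O
Why: One acidolysis removes the tert-butyl ester and the 4-methoxybenzyl ether and hydrolyses the acetal; the freed formyl and carboxyl groups, trans-diequatorial on C3 and C2, should close to the gamma-hydroxy-gamma-lactone (pseudo-acid).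

Step 15
Reactants: 31 [(3aR,4R,7S,7aS)-3,7-dihydroxy-4-isopropyl-1-oxooctahydro-2-benzofuran-7-yl]methyl (2E)-2-(hydroxymethyl)-3-[(1R,6R)-3-(hydroxymethyl)-6-isopropylcyclohex-2-en-1-yl]prop-2-enoate; 28 tert-butyl 2-(diethoxyphosphoryl)prop-2-enoate
Product: 34 tert-butyl (5aS,6R,9S,9aS)-9-hydroxy-9-{[((2E)-2-(hydroxymethyl)-3-[(1R,6R)-3-(hydroxymethyl)-6-isopropylcyclohex-2-en-1-yl]prop-2-enoyl)oxy]methyl}-6-isopropyl-1-oxo-1,3,5a,6,7,8,9,9a-octahydro-2-benzoxepine-4-carboxylate, via cesium formyl carboxylate 32 (not isolated), via phosphonate carbanion 33 (not isolated)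
Conditions: Cs2CO3 (0.5 equiv), DMF, 0 °C; then 28 (1.3 equiv), 0 °C → rt
Reagents that add atoms: none
Why: Proposed new method: the cesium salt of pseudo-acid 31 is the ring-opened trans formyl carboxylate 32, whose carboxylate oxygen adds in an oxa-Michael sense to the doubly activated alkene of 28 to give phosphonate carbanion 33, which attacks the neighbouring formyl group and loses cesium diethyl phosphate (intramolecular Horner–Wadsworth–Emmons), so the O–CH2 bond and the C=C bond form in one operation and the five-membered lactol-lactone is expanded by three carbons to the oxepinone. The closest known reaction type is the tandem Michael addition/intramolecular Horner–Wadsworth–Emmons or Wittig reaction of carbonyl-bearing alkoxide, phenoxide or thiolate donors with 2-phosphonoacrylates or vinylphosphonium salts (2,5-dihydrofurans, 2H-chromenes); the carboxylate donor and the seven-membered lactone are the untested elements. The ring closes by 7-exo-trig attack of the carbanion on the aldehyde, and an endocyclic double bond in a seven-membered ring can only be cis, which fixes the acrylate geometry with the ester trans to C5a. No stereocentre is created, and C5a and C9a stay trans-diequatorial, which is also the thermodynamic arrangement should the formyl-bearing carbon epimerise. The step needs selectivity for the carboxylate over the four hydroxyl groups: with only the acid deprotonated, alkoxide formation is negligible, a reversible hydroxyl adduct has no aldehyde within reach, and only the carboxylate adduct is drained irreversibly by phosphate loss.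

Step 16
Reactants: 34 tert-butyl (5aS,6R,9S,9aS)-9-hydroxy-9-{[((2E)-2-(hydroxymethyl)-3-[(1R,6R)-3-(hydroxymethyl)-6-isopropylcyclohex-2-en-1-yl]prop-2-enoyl)oxy]methyl}-6-isopropyl-1-oxo-1,3,5a,6,7,8,9,9a-octahydro-2-benzoxepine-4-carboxylate
Product: 35 (5aS,6R,9S,9aS)-9-hydroxy-9-{[((2E)-2-(hydroxymethyl)-3-[(1R,6R)-3-(hydroxymethyl)-6-isopropylcyclohex-2-en-1-yl]prop-2-enoyl)oxy]methyl}-6-isopropyl-1-oxo-1,3,5a,6,7,8,9,9a-octahydro-2-benzoxepine-4-carboxylic acid
Conditions: TFA/CH2Cl2 (1:4), 0 °C; toluene azeotrope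
Reagents that add atoms: none
Why: Acidolysis of the tert-butyl ester (E1 loss of 2-methylpropene) frees the acrylic acid without nucleophiles or base that could attack the allylic lactone, and touches no stereocentre.

**Compound list**

1 | 3-methylbutanal | CC(C)CC=O | starting material
2 | but-3-en-2-one | CC(=O)C=C | starting material
3 | (2R)-2-isopropyl-5-oxohexanal | CC(C)[C@H](C=O)CCC(C)=O | intermediate (not isolated)
4 | (4R)-4-isopropylcyclohex-2-en-1-one, (R)-cryptone | CC(C)[C@H]1CCC(=O)C=C1 | intermediate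
5 | vinylmagnesium bromide | C=C[Mg]Br | starting material
6 | bromomagnesium (3R,4R)-4-isopropyl-3-vinylcyclohex-1-en-1-olate | CC(C)[C@H]1CCC(O[Mg]Br)=C[C@@H]1C=C | intermediate (not isolated)
7 | (3R,4R)-4-isopropyl-3-vinylcyclohex-1-en-1-yl trifluoromethanesulfonate | CC(C)[C@H]1CCC(OS(=O)(=O)C(F)(F)F)=C[C@@H]1C=C | intermediate
8 | (3R,4R)-3-formyl-4-isopropylcyclohex-1-en-1-yl trifluoromethanesulfonate | CC(C)[C@H]1CCC(OS(=O)(=O)C(F)(F)F)=C[C@@H]1C=O | intermediate (not isolated)
9 | (3R,4R)-3-(dimethoxymethyl)-4-isopropylcyclohex-1-en-1-yl trifluoromethanesulfonate | CC(C)[C@H]1CCC(OS(=O)(=O)C(F)(F)F)=C[C@@H]1C(OC)OC | intermediate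
10 | (tributylstannyl)methanol | CCCC[Sn](CCCC)(CCCC)CO | starting material
11 | [(3R,4R)-3-(dimethoxymethyl)-4-isopropylcyclohex-1-en-1-yl]methanol | CC(C)[C@H]1CCC(CO)=C[C@@H]1C(OC)OC | intermediate
12 | [(3R,4R)-3-(dimethoxymethyl)-4-isopropylcyclohex-1-en-1-yl]methyl methanesulfonate | CC(C)[C@H]1CCC(COS(C)(=O)=O)=C[C@@H]1C(OC)OC | intermediate (not isolated)
13 | (3R,4R)-1-(chloromethyl)-3-(dimethoxymethyl)-4-isopropylcyclohex-1-ene | CC(C)[C@H]1CCC(CCl)=C[C@@H]1C(OC)OC | intermediate
14 | di-tert-butyl dicarbonate | CC(C)(C)OC(=O)OC(=O)OC(C)(C)C | starting material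
15 | {[(3R,4R)-3-(dimethoxymethyl)-4-isopropylcyclohex-1-en-1-yl]methyl}magnesium chloride | CC(C)[C@H]1CCC(C[Mg]Cl)=C[C@@H]1C(OC)OC | intermediate (not isolated)
16 | tert-butyl (1S,2R,3R)-2-(dimethoxymethyl)-3-isopropyl-6-methylidenecyclohexane-1-carboxylate | CC(C)[C@H]1CCC(=C)[C@@H](C(=O)OC(C)(C)C)[C@@H]1C(OC)OC | intermediate
17 | tert-butyl (1S,2R,3R,6S)-2-(dimethoxymethyl)-6-hydroxy-6-(hydroxymethyl)-3-isopropylcyclohexane-1-carboxylate | CC(C)[C@H]1CC[C@@](O)(CO)[C@@H](C(=O)OC(C)(C)C)[C@@H]1C(OC)OC | intermediate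
18 | tert-butyl (1S,2R,3R,6S)-2-(dimethoxymethyl)-6-hydroxy-3-isopropyl-6-{[(4-methylbenzenesulfonyl)oxy]methyl}cyclohexane-1-carboxylate | CC(C)[C@H]1CC[C@@](O)(COS(=O)(=O)c2ccc(C)cc2)[C@@H](C(=O)OC(C)(C)C)[C@@H]1C(OC)OC | intermediate
19 | (1R,6R)-3-(hydroxymethyl)-6-isopropylcyclohex-2-ene-1-carbaldehyde | CC(C)[C@H]1CCC(CO)=C[C@@H]1C=O | intermediate
20 | (4-methoxyphenyl)methanol | COc1ccc(CO)cc1 | starting material
21 | ethyl 2-(diethoxyphosphoryl)prop-2-enoate | C=C(C(=O)OCC)P(=O)(OCC)OCC | starting material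
22 | sodium salt of the carbanion of ethyl 2-(diethoxyphosphoryl)-3-[(4-methoxyphenyl)methoxy]propanoate | CCOC(=O)[C-](COCc1ccc(OC)cc1)P(=O)(OCC)OCC.[Na+] | intermediate (not isolated)
23 | ethyl (2E)-3-[(1R,6R)-3-(hydroxymethyl)-6-isopropylcyclohex-2-en-1-yl]-2-{[(4-methoxyphenyl)methoxy]methyl}prop-2-enoate | CC(C)[C@H]1CCC(CO)=C[C@@H]1/C=C(\COCc1ccc(OC)cc1)C(=O)OCC | intermediate
24 | (2E)-3-[(1R,6R)-3-(hydroxymethyl)-6-isopropylcyclohex-2-en-1-yl]-2-{[(4-methoxyphenyl)methoxy]methyl}prop-2-enoic acid | CC(C)[C@H]1CCC(CO)=C[C@@H]1/C=C(\COCc1ccc(OC)cc1)C(=O)O | intermediate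
25 | tert-butyl 2-(diethoxyphosphoryl)acetate | CCOP(=O)(CC(=O)OC(C)(C)C)OCC | starting material
26 | paraformaldehyde (as formaldehyde) | C=O | starting material
27 | tert-butyl 2-(diethoxyphosphoryl)-3-methoxypropanoate | COCC(C(=O)OC(C)(C)C)P(=O)(OCC)OCC | intermediate (not isolated)
28 | tert-butyl 2-(diethoxyphosphoryl)prop-2-enoate | C=C(C(=O)OC(C)(C)C)P(=O)(OCC)OCC | intermediate
29 | tert-butyl (3S,4S,5R,6R)-5-(dimethoxymethyl)-6-isopropyl-1-oxaspiro[2.5]octane-4-carboxylate | CC(C)[C@H]1CC[C@@]2(CO2)[C@@H](C(=O)OC(C)(C)C)[C@@H]1C(OC)OC | intermediate (not isolated)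
30 | tert-butyl (1S,2R,3R,6S)-2-(dimethoxymethyl)-6-hydroxy-6-{[((2E)-3-[(1R,6R)-3-(hydroxymethyl)-6-isopropylcyclohex-2-en-1-yl]-2-{[(4-methoxyphenyl)methoxy]methyl}prop-2-enoyl)oxy]methyl}-3-isopropylcyclohexane-1-carboxylate | CC(C)[C@H]1CC[C@@](O)(COC(=O)/C(=C/[C@H]2C=C(CO)CC[C@@H]2C(C)C)COCc2ccc(OC)cc2)[C@@H](C(=O)OC(C)(C)C)[C@@H]1C(OC)OC | intermediate
31 | [(3aR,4R,7S,7aS)-3,7-dihydroxy-4-isopropyl-1-oxooctahydro-2-benzofuran-7-yl]methyl (2E)-2-(hydroxymethyl)-3-[(1R,6R)-3-(hydroxymethyl)-6-isopropylcyclohex-2-en-1-yl]prop-2-enoate (pseudo-acid, lactol epimers) | CC(C)[C@H]1CC[C@@](O)(COC(=O)/C(=C/[C@H]2C=C(CO)CC[C@@H]2C(C)C)CO)[C@H]2C(=O)OC(O)[C@H]12 | intermediate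
32 | cesium (1S,2R,3R,6S)-2-formyl-6-hydroxy-6-{[((2E)-2-(hydroxymethyl)-3-[(1R,6R)-3-(hydroxymethyl)-6-isopropylcyclohex-2-en-1-yl]prop-2-enoyl)oxy]methyl}-3-isopropylcyclohexane-1-carboxylate | CC(C)[C@H]1CC[C@@](O)(COC(=O)/C(=C/[C@H]2C=C(CO)CC[C@@H]2C(C)C)CO)[C@@H](C(=O)[O-])[C@@H]1C=O.[Cs+] | intermediate (not isolated)
33 | cesium salt of the phosphonate carbanion from oxa-Michael addition of 32 to 28 (3-tert-butoxy-2-(diethoxyphosphoryl)-3-oxopropyl ester of 32) | CC(C)[C@H]1CC[C@@](O)(COC(=O)/C(=C/[C@H]2C=C(CO)CC[C@@H]2C(C)C)CO)[C@@H](C(=O)OC[C-](C(=O)OC(C)(C)C)P(=O)(OCC)OCC)[C@@H]1C=O.[Cs+] | intermediate (not isolated)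
34 | tert-butyl (5aS,6R,9S,9aS)-9-hydroxy-9-{[((2E)-2-(hydroxymethyl)-3-[(1R,6R)-3-(hydroxymethyl)-6-isopropylcyclohex-2-en-1-yl]prop-2-enoyl)oxy]methyl}-6-isopropyl-1-oxo-1,3,5a,6,7,8,9,9a-octahydro-2-benzoxepine-4-carboxylate | CC(C)[C@H]1CC[C@@](O)(COC(=O)/C(=C/[C@H]2C=C(CO)CC[C@@H]2C(C)C)CO)[C@H]2C(=O)OCC(C(=O)OC(C)(C)C)=C[C@H]12 | intermediate
35 | (5aS,6R,9S,9aS)-9-hydroxy-9-{[((2E)-2-(hydroxymethyl)-3-[(1R,6R)-3-(hydroxymethyl)-6-isopropylcyclohex-2-en-1-yl]prop-2-enoyl)oxy]methyl}-6-isopropyl-1-oxo-1,3,5a,6,7,8,9,9a-octahydro-2-benzoxepine-4-carboxylic acid (CNP0361406.2) | CC(C)[C@H]1CC[C@@](O)(COC(=O)/C(=C/[C@H]2C=C(CO)CC[C@@H]2C(C)C)CO)[C@H]2C(=O)OCC(C(=O)O)=C[C@H]12 | target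

**Step count and risks**

Total step count: 16. Longest linear sequence: 12 steps (steps 1–8, then 13–16).

Steps most likely to fail:

1. Step 15 (proposed new method). Reversal of the oxa-Michael step (loss of carboxylate from the carbanion) may outrun the seven-membered ring closure, or the hydroxyl groups may add to the phosphonoacrylate. The fallback sets out from 31 and makes the two bonds in separate, known steps. Wittig methylenation of the pseudo-acid (excess Ph3P=CH2, THF, –78 → 0 °C) should give the vinyl acid F1. O-Alkylation of its carboxylate with tert-butyl 2-(bromomethyl)acrylate (KHCO3, DMF) should give the diene ester F2. Ring-closing metathesis with the second-generation Hoveyda–Grubbs catalyst (toluene, 80 °C) closes the trisubstituted ring alkene and returns to the route at 34.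

2. Step 6. Wurtz coupling during formation of the allylic Grignard reagent, acylation at the primary instead of the ring carbon, or poor facial selectivity at C2 may intervene. The fallback sets out from 11 and delivers the carbon intramolecularly by a Still–Wittig [2,3]-sigmatropic rearrangement. Alkylation with Bu3SnCH2I (KH, THF) should give the stannylmethyl ether F3. Treatment with n-BuLi (THF, –78 °C) should give the homoallylic alcohol F4 with the exocyclic methylene. Oxidation with TEMPO/PhI(OAc)2 in aqueous MeCN should give the acid F5. Esterification with O-tert-butyl-N,N′-diisopropylisourea returns to the route at 16.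

3. Step 13. Base-induced opening of the epoxide by the adjacent ester enolate, retro-aldol cleavage of the tertiary alkoxide, or sluggish attack at the neopentyl-type CH2 may lower the yield. The fallback sets out from 17 and 24 and forms the ester by acylation. Silylation of 24 (TBSCl, imidazole, DMF; then K2CO3, MeOH/H2O to cleave the silyl ester) should give the silyl ether acid F6. Yamaguchi esterification (2,4,6-trichlorobenzoyl chloride, Et3N; then 17, DMAP, toluene) at the primary hydroxyl of 17 should give the ester F7. The conditions of step 14 then remove the silyl ether together with the other acid-labile groups and return to the route at 31.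

Further compounds
F1 | step 15 | (1S,2R,3R,6S)-6-hydroxy-6-{[((2E)-2-(hydroxymethyl)-3-[(1R,6R)-3-(hydroxymethyl)-6-isopropylcyclohex-2-en-1-yl]prop-2-enoyl)oxy]methyl}-3-isopropyl-2-vinylcyclohexane-1-carboxylic acid | CC(C)[C@H]1CC[C@@](O)(COC(=O)/C(=C/[C@H]2C=C(CO)CC[C@@H]2C(C)C)CO)[C@@H](C(=O)O)[C@@H]1C=C
F2 | step 15 | 2-(tert-butoxycarbonyl)prop-2-en-1-yl ester of F1 | CC(C)[C@H]1CC[C@@](O)(COC(=O)/C(=C/[C@H]2C=C(CO)CC[C@@H]2C(C)C)CO)[C@@H](C(=O)OCC(=C)C(=O)OC(C)(C)C)[C@@H]1C=C
F3 | step 6 | tributyl({[(3R,4R)-3-(dimethoxymethyl)-4-isopropylcyclohex-1-en-1-yl]methoxy}methyl)stannane | CC(C)[C@H]1CCC(COC[Sn](CCCC)(CCCC)CCCC)=C[C@@H]1C(OC)OC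
F4 | step 6 | [(1S,2R,3R)-2-(dimethoxymethyl)-3-isopropyl-6-methylidenecyclohexyl]methanol | CC(C)[C@H]1CCC(=C)[C@@H](CO)[C@@H]1C(OC)OC
F5 | step 6 | (1S,2R,3R)-2-(dimethoxymethyl)-3-isopropyl-6-methylidenecyclohexane-1-carboxylic acid | CC(C)[C@H]1CCC(=C)[C@@H](C(=O)O)[C@@H]1C(OC)OC
F6 | step 13 | (2E)-3-[(1R,6R)-3-{[(tert-butyldimethylsilyl)oxy]methyl}-6-isopropylcyclohex-2-en-1-yl]-2-{[(4-methoxyphenyl)methoxy]methyl}prop-2-enoic acid | CC(C)[C@H]1CCC(CO[Si](C)(C)C(C)(C)C)=C[C@@H]1/C=C(\COCc1ccc(OC)cc1)C(=O)O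
F7 | step 13 | tert-butyldimethylsilyl ether of 30 at the allylic CH2OH | CC(C)[C@H]1CC[C@@](O)(COC(=O)/C(=C/[C@H]2C=C(CO[Si](C)(C)C(C)(C)C)CC[C@@H]2C(C)C)COCc2ccc(OC)cc2)[C@@H](C(=O)OC(C)(C)C)[C@@H]1C(OC)OC
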